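**Retrosynthetic overview**

1. Drimane numbering is used: ring A = C1–C5 and C10 (C4 carries two CH3), ring B = C5–C10 (C8–CH3, C10–CH3), C11 = the exocyclic C(Cl)(aryl). The quinone is made last by para-oxidation of a 3-methoxy-5-alkenylphenol, after Wolff–Kishner removal of a ring A carbonyl (C2) left by the key step.
2. Key disconnection: C5–C6 (ring B) and C10–C1 (ring A) are formed in one cationic cascade from an open chain. A primary arenesulfonate at C6 is displaced by the (E)-C5=C10 alkene, and the resulting C10 cation is trapped by a silyl enol ether (C1=C2).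
3. Enabling feature: the tetrasubstituted C9=C11(Cl)(aryl) alkene exocyclic to ring B, between the C8 methine and C10. It makes the C10 cation allylic, and A(1,3) strain between Cl on C11 and the C8 substituents forces C8–CH3 axial, so C8 alone dictates C5 and C10. The (E)-C5=C10 alkene gives the trans ring fusion, and the C4 gem-dimethyl group speeds closure of ring A.
4. The open chain is joined at C9–C10 by Negishi coupling. One half comes from anti-iodochlorination of an aryl alkyne (sets the C9=C11 geometry). The other is an alkenylzirconium made from mesityl oxide and propyne (sets the C5=C10 geometry and the C4 gem-dimethyl group).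
5. C8 is the only preset stereocentre (asymmetric hydrogenation of α-methylene-γ-butyrolactone). Order of ring formation: arene (bought), then ring B, then ring A in the same operation, then the quinone by oxidation.

Key step: step 11

Assumption: in step 1 the (R)-BINAP ruthenium catalyst is taken to deliver the (S)-lactone; if the sense of induction proves to be the opposite, the (S)-ligand is used instead.

**Step 1**
Reactants: 1 α-methylene-γ-butyrolactone
Product: 2 (3S)-3-methyloxolan-2-one
Conditions: Ru(OAc)2((R)-BINAP) (cat.), H2 (100 atm), CH2Cl2, 50 °C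
Reagents that add atoms: none
Why: Ru–BINAP asymmetric hydrogenation of the exocyclic α-methylene lactone, in which the lactone carbonyl binds ruthenium so that hydrogen is delivered to one enantioface, should set the future C8 methyl stereocentre as (S).

**Step 2**
Reactants: 2 (3S)-3-methyloxolan-2-one
Product: 3 (3S)-3-methyloxolan-2-ol (lactol, both anomers)
Conditions: i-Bu2AlH, CH2Cl2, −78 °C; aq. potassium sodium tartrate
Reagents that add atoms: none
Why: Partial hydride reduction of a γ-lactone at low temperature stops at the tetrahedral aluminium acetal and gives the lactol on work-up without touching the stereocentre.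

**Step 3**
Reactants: 3 (3S)-3-methyloxolan-2-ol
Product: 4 (3S)-3-methylpent-4-yn-1-ol
Conditions: dimethyl (1-diazo-2-oxopropyl)phosphonate, K2CO3, MeOH, 0 °C to rt
Reagents that add atoms: Ohira–Bestmann reagent, dimethyl (1-diazo-2-oxopropyl)phosphonate, CC(=O)C(=[N+]=[N-])P(=O)(OC)OC
Why: The open hydroxy-aldehyde form of the lactol undergoes Seyferth–Gilbert homologation with the Ohira–Bestmann reagent under mild carbonate conditions, which turns CHO into C≡CH (the future C9 and C11) with little risk to the adjacent stereocentre.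

**Step 4**
Reactants: 5 3-bromo-5-methoxyphenol
Product: 6 3-bromo-5-methoxyphenyl pivalate
Conditions: pivaloyl chloride, Et3N, DMAP (cat.), CH2Cl2, 0 °C to rt
Reagents that add atoms: pivaloyl chloride, CC(C)(C)C(Cl)=O
Why: Acylation of the phenol (nucleophilic acyl substitution) masks the future quinone oxygen as a robust ester that also lowers the reactivity of the ring towards ICl in step 7.

**Step 5**
Reactants: 4 (3S)-3-methylpent-4-yn-1-ol; 6 3-bromo-5-methoxyphenyl pivalate
Product: 7 3-[(3S)-5-hydroxy-3-methylpent-1-yn-1-yl]-5-methoxyphenyl pivalate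
Conditions: PdCl2(PPh3)2 (cat.), CuI (cat.), Et3N/THF, 60 °C
Reagents that add atoms: none
Why: Sonogashira coupling joins the aryl bromide and the terminal alkyne under conditions that tolerate the free primary alcohol and the pivalate.

**Step 6**
Reactants: 7 3-[(3S)-5-hydroxy-3-methylpent-1-yn-1-yl]-5-methoxyphenyl pivalate
Product: 8 3-methoxy-5-[(3S)-3-methyl-5-(4-nitrophenylsulfonyloxy)pent-1-yn-1-yl]phenyl pivalate
Conditions: 4-nitrobenzenesulfonyl chloride, Et3N, DMAP (cat.), CH2Cl2, −10 °C
Reagents that add atoms: 4-nitrobenzenesulfonyl chloride, O=S(=O)(Cl)c1ccc(cc1)[N+](=O)[O-]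
Why: Sulfonylation of the primary alcohol installs at C6 the arenesulfonate leaving group that later starts the key cyclisation and that is inert to ICl and to organozinc coupling.

**Step 7**
Reactants: 8 3-methoxy-5-[(3S)-3-methyl-5-(4-nitrophenylsulfonyloxy)pent-1-yn-1-yl]phenyl pivalate
Product: 9 3-[(1E,3S)-1-chloro-2-iodo-3-methyl-5-(4-nitrophenylsulfonyloxy)pent-1-en-1-yl]-5-methoxyphenyl pivalate
Conditions: ICl (1.05 equiv), CH2Cl2, −78 °C
Reagents that add atoms: iodine monochloride, ClI
Why: Electrophilic anti-addition of ICl to the aryl alkyne (iodonium ion opened by chloride at the benzylic carbon) should place Cl on C11 and I on C9 trans to each other, which fixes the C9=C11 geometry of the target (Cl cis to C8) and leaves a vinyl iodide for coupling.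

**Step 8**
Reactants: 10 mesityl oxide; 11 1-propynyllithium
Product: 13 4,4-dimethylhept-5-yn-2-one, via B-(1-propynyl)-9-BBN 12 (not isolated)
Conditions: 11, B-methoxy-9-borabicyclo[3.3.1]nonane, THF, −78 °C; BF3·OEt2; then 10, pentane/THF, rt; aqueous work-up
Reagents that add atoms: none
Why: The alkynylborane adds in 1,4-fashion to the s-cis enone through a six-membered cyclic transition state (conjugate alkynylation), which creates the quaternary C4 with its two methyl groups.

**Step 9**
Reactants: 13 4,4-dimethylhept-5-yn-2-one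
Product: 14 triisopropyl[(4,4-dimethylhept-1-en-5-yn-2-yl)oxy]silane
Conditions: LiN(i-Pr)2, THF, −78 °C; TIPSOTf, −78 to 0 °C
Reagents that add atoms: triisopropylsilyl trifluoromethanesulfonate, CC(C)[Si](OS(=O)(=O)C(F)(F)F)(C(C)C)C(C)C
Why: Kinetic deprotonation at the methyl group (the methylene is neopentyl) followed by O-silylation gives the terminal silyl enol ether, the nucleophile that later closes ring A (regioselective enol silane formation).

**Step 10**
Reactants: 14 triisopropyl[(4,4-dimethylhept-1-en-5-yn-2-yl)oxy]silane; 9 3-[(1E,3S)-1-chloro-2-iodo-3-methyl-5-(4-nitrophenylsulfonyloxy)pent-1-en-1-yl]-5-methoxyphenyl pivalate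
Product: 17 3-[(1E,3E)-1-chloro-3,5,5-trimethyl-2-[(2S)-4-(4-nitrophenylsulfonyloxy)butan-2-yl]-7-(triisopropylsilyloxy)octa-1,3,7-trien-1-yl]-5-methoxyphenyl pivalate, via alkenylzirconocene chloride 15 (not isolated), via alkenylzinc chloride 16 (not isolated)
Conditions: 14, Cp2Zr(H)Cl, THF, rt to 40 °C; ZnCl2, 0 °C; then 9, Pd(PPh3)4 (cat.), THF, 40 °C
Reagents that add atoms: none
Why: Hydrozirconation adds H and Zr syn across the internal alkyne with Zr on the less hindered methyl-bearing carbon, and transmetalation to zinc followed by Negishi coupling at the C–I bond (far more reactive than C–Cl) proceeds with retention at both alkenes, giving the (E)-C5=C10 alkene and C10 cis to the aryl group.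

**Step 11**
Reactants: 17 3-[(1E,3E)-1-chloro-3,5,5-trimethyl-2-[(2S)-4-(4-nitrophenylsulfonyloxy)butan-2-yl]-7-(triisopropylsilyloxy)octa-1,3,7-trien-1-yl]-5-methoxyphenyl pivalate
Product: 20 3-{(E)-chloro[(2S,4aS,8aS)-2,5,5,8a-tetramethyl-7-oxo-octahydronaphthalen-1(2H)-ylidene]methyl}-5-methoxyphenyl pivalate, via C10 allyl cation 18 (not isolated), via silyl oxocarbenium ion 19 (not isolated)
Conditions: 1,1,1,3,3,3-hexafluoropropan-2-ol (high dilution), 2,6-di-tert-butyl-4-methylpyridine, 40 °C; then aq. HCl/THF, rt
Reagents that add atoms: none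
Why: In the strongly ionising, non-nucleophilic solvent the trisubstituted (E)-C5=C10 alkene displaces the primary sulfonate at C6 with π-participation through a chair-like transition state (ring B: 6-exo-tet at C6, 6-endo with respect to the alkene, Markovnikov so that charge develops at the tertiary, allylic C10 and not at C5), and cation 18 is trapped at C10 by C1 of the silyl enol ether (ring A: 6-endo closure onto the enol ether, helped by the C4 gem-dimethyl group) to give 19, which loses silicon to the solvent. The closest known reaction type is the alkene-assisted solvolytic polyene bicyclisation of dienyl primary arenesulfonates, combined with the established enol-silane termination of cation–olefin cyclisations. C5 and C10 arise from antiperiplanar addition of C6 and C1 across the (E)-alkene in a chair–chair array, which gives the trans ring fusion (5-H anti to 10-CH3) and the quaternary C10. The absolute sense comes from C8 alone: A(1,3) strain between Cl on C11 (cis to C8) and the C8 substituents holds C8–H in the plane of the C9=C11 bond, so C8–CH3 is axial in the ring B chair and C6 can reach only one face of the C5=C10 bond, which places 8-CH3 and 10-CH3 syn (5S,8S,10S). The step needs capture at C10 instead of C11 (six- versus eight-membered ring), capture by carbon faster than proton loss or Friedel–Crafts closure of the aryl group onto C10 (secured by the far more nucleophilic enol silane), and no direct reaction between the two chain ends (the enol silane could reach C6 only through a ten-membered ring). The C9=C11 geometry set in step 7 should be retained because the crowded cation is captured faster than it can rotate about the C9–C11 bond.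

**Step 12**
Reactants: 20 3-{(E)-chloro[(2S,4aS,8aS)-2,5,5,8a-tetramethyl-7-oxo-octahydronaphthalen-1(2H)-ylidene]methyl}-5-methoxyphenyl pivalate
Product: 22 3-{(E)-chloro[(2S,4aS,8aS)-2,5,5,8a-tetramethyloctahydronaphthalen-1(2H)-ylidene]methyl}-5-methoxyphenol, via hydrazone 21 (not isolated)
Conditions: N2H4·H2O, KOH, diethylene glycol, 130 °C then 200 °C; aq. HCl
Reagents that add atoms: none
Why: Wolff–Kishner reduction (Huang-Minlon conditions) converts the unhindered ring A ketone into CH2 via the hydrazone while the hot alkali cleaves the pivalate, and the tetrasubstituted vinyl chloride, which has no hydrogen on C9 for elimination, should survive.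

**Step 13**
Reactants: 22 3-{(E)-chloro[(2S,4aS,8aS)-2,5,5,8a-tetramethyloctahydronaphthalen-1(2H)-ylidene]methyl}-5-methoxyphenol
Product: 23 2-{(E)-chloro[(2S,4aS,8aS)-2,5,5,8a-tetramethyloctahydronaphthalen-1(2H)-ylidene]methyl}-6-methoxycyclohexa-2,5-diene-1,4-dione (target)
Conditions: (KO3S)2NO, KH2PO4, acetone/H2O, rt
Reagents that add atoms: potassium nitrosodisulfonate, [K+].[K+].[O]N(S([O-])(=O)=O)S([O-])(=O)=O
Why: Oxidation of a phenol with a free para position by potassium nitrosodisulfonate (Teuber reaction) gives the para-quinone, here at the carbon between OCH3 and the side chain, without affecting the stereocentres or the chloroalkene.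

**Compound list**

1 | α-methylene-γ-butyrolactone (3-methylideneoxolan-2-one) | C=C1CCOC1=O | starting material
2 | (3S)-3-methyloxolan-2-one | O=C1[C@@H](C)CCO1 | intermediate
3 | (3S)-3-methyloxolan-2-ol (lactol, both anomers) | OC1[C@@H](C)CCO1 | intermediate
4 | (3S)-3-methylpent-4-yn-1-ol | C#C[C@@H](C)CCO | intermediate
5 | 3-bromo-5-methoxyphenol | COc1cc(O)cc(Br)c1 | starting material
6 | 3-bromo-5-methoxyphenyl pivalate | COc1cc(Br)cc(OC(=O)C(C)(C)C)c1 | intermediate
7 | 3-[(3S)-5-hydroxy-3-methylpent-1-yn-1-yl]-5-methoxyphenyl pivalate | COc1cc(OC(=O)C(C)(C)C)cc(c1)C#C[C@@H](C)CCO | intermediate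
8 | 3-methoxy-5-[(3S)-3-methyl-5-(4-nitrophenylsulfonyloxy)pent-1-yn-1-yl]phenyl pivalate | COc1cc(OC(=O)C(C)(C)C)cc(c1)C#C[C@@H](C)CCOS(=O)(=O)c1ccc(cc1)[N+](=O)[O-] | intermediate
9 | 3-[(1E,3S)-1-chloro-2-iodo-3-methyl-5-(4-nitrophenylsulfonyloxy)pent-1-en-1-yl]-5-methoxyphenyl pivalate (Cl and I trans) | COc1cc(OC(=O)C(C)(C)C)cc(c1)/C(Cl)=C(\I)[C@@H](C)CCOS(=O)(=O)c1ccc(cc1)[N+](=O)[O-] | intermediate
10 | mesityl oxide (4-methylpent-3-en-2-one) | CC(=O)C=C(C)C | starting material
11 | 1-propynyllithium | CC#C[Li] | starting material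
12 | B-(1-propynyl)-9-borabicyclo[3.3.1]nonane | CC#CB1C2CCCC1CCC2 | intermediate
13 | 4,4-dimethylhept-5-yn-2-one | CC#CC(C)(C)CC(C)=O | intermediate
14 | triisopropyl[(4,4-dimethylhept-1-en-5-yn-2-yl)oxy]silane | CC#CC(C)(C)CC(=C)O[Si](C(C)C)(C(C)C)C(C)C | intermediate
15 | chlorobis(cyclopentadienyl)[(2E)-4,4-dimethyl-6-(triisopropylsilyloxy)hepta-2,6-dien-2-yl]zirconium (Zr trans to the quaternary carbon) | Cl[Zr](C1C=CC=C1)(C1C=CC=C1)/C(C)=C/C(C)(C)CC(=C)O[Si](C(C)C)(C(C)C)C(C)C | intermediate
16 | chloro[(2E)-4,4-dimethyl-6-(triisopropylsilyloxy)hepta-2,6-dien-2-yl]zinc | Cl[Zn]/C(C)=C/C(C)(C)CC(=C)O[Si](C(C)C)(C(C)C)C(C)C | intermediate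
17 | 3-[(1E,3E)-1-chloro-3,5,5-trimethyl-2-[(2S)-4-(4-nitrophenylsulfonyloxy)butan-2-yl]-7-(triisopropylsilyloxy)octa-1,3,7-trien-1-yl]-5-methoxyphenyl pivalate | COc1cc(OC(=O)C(C)(C)C)cc(c1)/C(Cl)=C(\C(C)=C\C(C)(C)CC(=C)O[Si](C(C)C)(C(C)C)C(C)C)[C@@H](C)CCOS(=O)(=O)c1ccc(cc1)[N+](=O)[O-] | intermediate
18 | C10 allyl cation: ring B closed (C5–C6 formed), tertiary cation at C10 next to the C9=C11 chloroalkene, ring A still open, 5R and 8S | COc1cc(OC(=O)C(C)(C)C)cc(c1)/C(Cl)=C1/[C@@H](C)CC[C@H]([C+]1C)C(C)(C)CC(=C)O[Si](C(C)C)(C(C)C)C(C)C | intermediate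
19 | O-triisopropylsilyl oxocarbenium ion of 20 (both rings closed, trans-fused) | COc1cc(OC(=O)C(C)(C)C)cc(c1)/C(Cl)=C1/[C@@H](C)CC[C@H]2C(C)(C)CC(=[O+][Si](C(C)C)(C(C)C)C(C)C)C[C@]12C | intermediate
20 | 3-{(E)-chloro[(2S,4aS,8aS)-2,5,5,8a-tetramethyl-7-oxo-octahydronaphthalen-1(2H)-ylidene]methyl}-5-methoxyphenyl pivalate (trans-decalin, ketone at C2 of ring A) | COc1cc(OC(=O)C(C)(C)C)cc(c1)/C(Cl)=C1/[C@@H](C)CC[C@H]2C(C)(C)CC(=O)C[C@]12C | intermediate
21 | hydrazone of the ring A ketone (phenol already free) | COc1cc(O)cc(c1)/C(Cl)=C1/[C@@H](C)CC[C@H]2C(C)(C)CC(=NN)C[C@]12C | intermediate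
22 | 3-{(E)-chloro[(2S,4aS,8aS)-2,5,5,8a-tetramethyloctahydronaphthalen-1(2H)-ylidene]methyl}-5-methoxyphenol | COc1cc(O)cc(c1)/C(Cl)=C1/[C@@H](C)CC[C@H]2C(C)(C)CCC[C@]12C | intermediate
23 | 2-{(E)-chloro[(2S,4aS,8aS)-2,5,5,8a-tetramethyloctahydronaphthalen-1(2H)-ylidene]methyl}-6-methoxycyclohexa-2,5-diene-1,4-dione | COC1=CC(=O)C=C(/C(Cl)=C2/[C@@H](C)CC[C@H]3C(C)(C)CCC[C@]23C)C1=O | target

**Summary**

Total step count: 13.
Longest linear sequence: 10 steps (steps 1, 2, 3, 5, 6, 7, 10, 11, 12, 13).

**Steps most likely to fail**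

Risk at step 11 (key cyclisation). Ionisation of the primary sulfonate may be too slow at the hindered C5 terminus. The enol silane may then be protonated by the solvent before the C10 cation exists, and the cation would be lost by proton loss, by oxygen capture or by Friedel–Crafts closure onto the aryl ring. The fallback sets out from 17 and replaces sulfonate ionisation by carbonyl activation. Kornblum oxidation (DMSO, NaHCO3, 100 °C) should convert the sulfonate into the aldehyde F1. MeAlCl2 in CH2Cl2 at −78 °C under high dilution should then start the same bicyclisation from the activated aldehyde (Prins-type initiation, same chair–chair course) to give the C6 hydroxy ketone F2. Dess–Martin oxidation should give the C2,C6-diketone F3. The Wolff–Kishner conditions of step 12 should then remove both carbonyl groups and the pivalate (C5, now next to a carbonyl, can equilibrate to the trans ring fusion), coming back to the route at 22.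

Risk at step 10 (hydrozirconation and coupling). Transmetalation and reductive elimination between two hindered alkenyl partners may be slow. Competing processes are protodemetalation, hydrozirconation of the enol ether, and loss of ICl from 9 after oxidative addition. The fallback sets out from 14 and separates the two events. Hydroboration with pinacolborane catalysed by Cp2Zr(H)Cl (CH2Cl2, rt) should give the isolable alkenylboronate F4 (boron trans to the quaternary carbon). After purification it can be used in excess in a Suzuki–Miyaura coupling with 9 (PdCl2(dppf), K3PO4, THF/H2O, 50 °C), coming back to the route at 17.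

Risk at step 12 (Wolff–Kishner reduction). Hot alkaline hydrazine may reduce or isomerise the chloroalkene (adventitious diimide, addition–elimination) or degrade the electron-rich phenolate. The fallback sets out from 20 and removes the carbonyl by a radical route. NaBH4 in MeOH should give the C2 alcohol F5. 1,1'-Thiocarbonyldiimidazole with DMAP should give the imidazolyl thiocarbonate F6. Bu3SnH with AIBN in toluene at 100 °C (Barton–McCombie deoxygenation) should give the deoxygenated pivalate F7. K2CO3 in MeOH should then cleave the ester, coming back to the route at 22.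

**Further compounds**

F1 | step 11 | 3-[(1E,3E)-1-chloro-3,5,5-trimethyl-2-[(2S)-4-oxobutan-2-yl]-7-(triisopropylsilyloxy)octa-1,3,7-trien-1-yl]-5-methoxyphenyl pivalate | COc1cc(OC(=O)C(C)(C)C)cc(c1)/C(Cl)=C(\C(C)=C\C(C)(C)CC(=C)O[Si](C(C)C)(C(C)C)C(C)C)[C@@H](C)CC=O
F2 | step 11 | C6-hydroxy derivative of ketone 20 (OH on the ring B carbon next to C5, both C6 epimers) | COc1cc(OC(=O)C(C)(C)C)cc(c1)/C(Cl)=C1/[C@@H](C)CC(O)[C@H]2C(C)(C)CC(=O)C[C@]12C
F3 | step 11 | C2,C6-diketone (20 with an additional carbonyl at C6, trans ring fusion) | COc1cc(OC(=O)C(C)(C)C)cc(c1)/C(Cl)=C1/[C@@H](C)CC(=O)[C@H]2C(C)(C)CC(=O)C[C@]12C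
F4 | step 10 | 2-[(2Z)-4,4-dimethyl-6-(triisopropylsilyloxy)hepta-2,6-dien-2-yl]-4,4,5,5-tetramethyl-1,3,2-dioxaborolane (boron trans to the quaternary carbon) | CC1(C)OB(OC1(C)C)/C(C)=C/C(C)(C)CC(=C)O[Si](C(C)C)(C(C)C)C(C)C
F5 | step 12 | C2 alcohol from ketone 20 (both C2 epimers) | COc1cc(OC(=O)C(C)(C)C)cc(c1)/C(Cl)=C1/[C@@H](C)CC[C@H]2C(C)(C)CC(O)C[C@]12C
F6 | step 12 | O-(imidazol-1-ylthiocarbonyl) derivative of F5 | COc1cc(OC(=O)C(C)(C)C)cc(c1)/C(Cl)=C1/[C@@H](C)CC[C@H]2C(C)(C)CC(OC(=S)n3ccnc3)C[C@]12C
F7 | step 12 | 3-{(E)-chloro[(2S,4aS,8aS)-2,5,5,8a-tetramethyloctahydronaphthalen-1(2H)-ylidene]methyl}-5-methoxyphenyl pivalate | COc1cc(OC(=O)C(C)(C)C)cc(c1)/C(Cl)=C1/[C@@H](C)CC[C@H]2C(C)(C)CCC[C@]12C
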